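## Structural features

The target is a labdane: a trans-fused decalin (ring A = C1–C5 and C10, ring B = C5–C10) whose ring B holds a tetrasubstituted C8=C9 alkene carrying the C17 methyl on C8 and, on C9, a five-carbon chain (C11–C15) that ends in an (E)-trisubstituted allylic alcohol. Ring A carries a gem-dimethyl group on C4 and an isolated acetoxy stereocentre at C2; ring B carries four contiguous stereocentres, the quaternary C10 (methyl, taken as β), C5 (H α), C6 (OAc β, axial and syn to both the C10 methyl and the 4β methyl) and C7 (OAc α, allylic). The 6β,7α-diacetate is therefore a trans-diaxial pair next to a crowded ring fusion. Fragile points are the three acetates (cleavage, and migration whenever a neighbouring hydroxyl is free), the allylic C7–O bond, the C7 hydrogen once C6 is a ketone, and the need to keep the primary C15 hydroxyl free while three secondary hydroxyls are acetylated. The real difficulty is the quaternary C10 in the correct relation to the remote C2 oxygen, together with the oxygen pattern at C6 and C7. The key step uses the fact that O2 and the C10–C9 bond are cis-1,3 on ring A and that C9 bears C11: an ester from O2 to C11 can hold an alkyne carbon (C9) over the α face of C10 of a ring A diene C10=C5–C6=C7. The same cycloaddition places a heteroatom handle on C7 and leaves C5=C6 for H5 and O6.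

## Logic of the disconnections

**32 to 25 and 30.** The C12–C13 bond is cut (sp3–sp2). The (E) geometry of C13=C14 is then bought ready-made in 30, and the chain arrives with its hydroxyl free on a core that already carries all three acetates, so no protecting group is needed at C15. The forward step must hydroborate only the monosubstituted alkene of 25 and couple in the presence of three esters, one of them allylic.

**25 to 24 to 23.** The three acetyl C–O bonds are cut together, then the C7 silyl ether. One acetylation serves all three ring hydroxyls. The demand is that the hindered axial 6β-hydroxyl be acylated.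

**23 to 22 to 21.** The C11=C12 bond is cut back to an aldehyde, and the aldehyde to the primary allylic alcohol. This reduces the chain problem to the one carbon (C11) that the tether leaves behind. The forward steps need an oxidant that touches only the allylic hydroxyl and a methylenation of a hindered enal.

**21 to 20 to 19.** The C6 configuration is traced to a ketone and the ketone to the 6α-alcohol. Direct β-face delivery of oxygen to C6 is blocked by two syn-axial methyl groups, whereas hydride comes readily from the α face. The demand is that the C7 hydrogen next to the ketone is not exposed to base.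

**19 to 17 (via 18).** The C6–O and C5–H bonds are cut back to the C5=C6 alkene. One syn addition from the α face sets the trans ring fusion and puts oxygen on C6. A 5α-H trans fusion cannot coexist comfortably with the 2,11-lactone, because the lactone forces the C10–C9 bond axial on ring A. The tether therefore has to be cut before this step, and the hydroboration is placed after the lactone opening for that reason.

**17 to 16 to 15 to 14 to 13.** The two acetates, the C11–O2 bond of the lactone (reductive opening), the silyl ether and finally the C7–O bond (from C7–B) are traced back. This brings the route back to the cycloadduct with every later stereocentre still to come from substrate control. The demand is an oxidation of an allylic C–B bond with retention in the presence of an unsaturated lactone.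

**13 to 12.** The C9–C10 and C7–C8 bonds are cut (key step). Ring B and the temporary lactone vanish together, C10 and C7 lose their configuration, and what remains is a monocyclic ester. The forward step must be a thermal intramolecular [4+2] reaction onto a tetrasubstituted diene terminus.

**12 to 10 and 11.** The ester C–O bond is cut. The dienophile is a commercial acid. The esterification must not isomerise the ynoate or disturb the boronate.

**10 to 9 to 7 and 8.** The O–Si bond and then the C7–B bond are cut. Hydroboration of a terminal alkyne fixes the (E) geometry that later becomes the C7 configuration. The catalyst must leave the ring alkene alone.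

**7 to 4 and 5 (via 6).** The C5–C6 bond is cut (sp2–sp). The diene carbons come from a two-carbon alkyne and a ring triflate.

**4 to 2 to 1.** The enol triflate is traced to the ketone, whose only enolisable position is the one required, and the silyl ether to the chiral pool carbinol that becomes C2.

**30 to 29 to 27 to 26.** The C–I bond is traced to a syn hydrometallation of a commercial alkyne. The silyl ether is there only to steer the metal to the methyl-bearing carbon.

## Other disconnections considered

**Alternative 1:** The cut goes through ring A at C1–C10 and C4–C5. In the forward sense the quinone A2 (2,6-dimethyl-1,4-benzoquinone) would react at one of its two equivalent methyl-bearing double bonds with the siloxydiene A3 (the triisopropylsilyl dienol ether of mesityl oxide) under a chiral oxazaborolidinium triflimide. A basic work-up would be expected to epimerise C5 and give the trans-fused enedione A1.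
- In its favour: it is convergent, both partners are cheap, and ring A with both ring-fusion centres comes from one catalytic enantioselective operation. Oxygen is already on C2, C6 and C9, and the C7=C8 enone invites a 1,2-addition at C9 followed by allylic transposition to bring oxygen to C7 and the alkene to C8=C9.
- Against it here: the diene terminus that must bond to C5 is gem-dimethylated, so one methyl is cis on the diene and the s-cis form is strained, which makes this class of diene a slow partner. Regiochemistry and face selection rest on how the catalyst binds one of two different quinone carbonyls. C2 is not set (it is an enol ether), C7 has no oxygen, and the C9 carbonyl between C10 and the C8 methyl is a hindered site for the chain.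
- Comparison: on step economy to the bicyclic core A1 is the better (two or three steps against seven). On absolute control the two are equal in kind, catalyst control against a chiral pool carbinol that physically delivers the dienophile. On mechanism both are [4+2] reactions that make a quaternary centre, but the intramolecular version cannot give the wrong regiochemistry or face. On the later redox work the chosen plan is ahead, since its C7 heteroatom arrives with the right configuration and C2 never has to be set.

**Alternative 2:** The cut is at C9–C10, with a sacrificial bond from C1 to the central allene carbon. Irradiation of the ring A enone A5 with allene A6 would give the head-to-head methylenecyclobutane A4. Ozonolysis and retro-Claisen opening of the resulting 1,3-diketone would then leave C10 quaternary with a two-carbon acid chain.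
- In its favour: enone–allene photocycloaddition is a dependable way to make a quaternary carbon β to a ketone. Addition anti to the C5 substituent would give the required trans relation between the new C10–C9 bond and C6, and the C2 carbonyl and the gem-dimethyl group come with the enone.
- Against it here: only one bond of the target skeleton is made and no ring of the target is closed. Ring B, the tetrasubstituted alkene, both ring B oxygens and the chain all remain. A5 needs its own enantioselective synthesis, the β-carbon sits next to a substituted C5 and a quaternary C4, and C2 must still be reduced selectively later.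
- Comparison: for the single task of making C10, A4 is probably the equal or the better of the chosen cycloaddition in reliability, since no strained bridged transition state is involved. In structure gained per step and in step economy the chosen plan is clearly ahead (two skeletal bonds, ring B, two stereocentres and a C7 handle). Stereochemically the chosen plan transfers chirality from C2 to C10 through a bond, whereas A4 relies on steric shielding.

**Alternative 3:** The cuts are C5–C10 and C6–C7. On heating, the (E)-nitroalkene of the acyclic triene A8 would add across its C7=C8–C9=C10 diene through the C1–C4 tether to give the decalin A7.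
- In its favour: both rings, two bonds and four contiguous stereocentres (C5, C6, C7, C10) come from one step. The nitro group is a masked C6 carbonyl, the C7 oxygen is in place, and C11–C13 with C16 are already attached. On these counts it is better than the chosen plan, which builds one ring of the target and adds the chain later.
- Against it here: A8 needs a tetrasubstituted C9=C10 alkene of defined geometry with four different carbon substituents, plus an (E)-enol ether. The fully substituted diene terminus suffers allylic strain in the s-cis form. Four stereocentres are set only through the folding of a tether that carries one silyloxy group, so endo/exo and facial options multiply. The β-alkoxy nitro unit is prone to base-induced loss of the C7 alkoxide, and turning a hindered secondary nitro group into a carbonyl is demanding.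
- Comparison: structurally A7 is the more complete intermediate. Mechanistically both are thermal intramolecular [4+2] reactions, but the chosen one has its selectivity enforced by geometry (one reachable face, one regiochemistry, C7 from alkene geometry), whereas A7 depends on conformational preference. After the key step the alternative would probably be shorter; before it, it is longer and less certain.

Key step: step 7

Remark: α and β are used with the C10 methyl (C20) defined as β, and labdane numbering is kept for all bicyclic intermediates (C17 on C8, C18 and C19 on C4, C20 on C10).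
Remark: the (4R)-carbinol of 1 maps onto C2 with the 2α configuration; 30 is made in three steps (19–21) and is not assumed to be purchasable.

## Steps

**Step 1**
Reactants: 1 (4R,6R)-4-hydroxy-2,2,6-trimethylcyclohexan-1-one (actinol)
Product: 2 (4R,6R)-4-[(tert-butyldimethylsilyl)oxy]-2,2,6-trimethylcyclohexan-1-one
Conditions: TBSCl, imidazole, DMF, rt
Reagents that add atoms: tert-butyldimethylsilyl chloride, CC(C)(C)[Si](C)(C)Cl
Why: Standard silyl ether formation on a secondary alcohol; the ketone and both stereocentres are untouched, and the ether masks the hydroxyl against the amide base of step 2.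

**Step 2**
Reactants: 2 (4R,6R)-4-[(tert-butyldimethylsilyl)oxy]-2,2,6-trimethylcyclohexan-1-one
Product: 4 (R)-4-[(tert-butyldimethylsilyl)oxy]-2,6,6-trimethylcyclohex-1-en-1-yl trifluoromethanesulfonate, via lithium enolate 3 (not isolated)
Conditions: LiN(i-Pr)2, THF, −78 °C; then PhNTf2, −78 °C → rt
Reagents that add atoms: N-phenylbis(trifluoromethanesulfonimide), O=S(=O)(N(c1ccccc1)S(=O)(=O)C(F)(F)F)C(F)(F)F; LiN(i-Pr)2 (lithium of 3 only), [Li]N(C(C)C)C(C)C
Why: Deprotonation can occur only at C6 because C2 is quaternary, and O-sulfonylation of the enolate (enol triflate formation) should give the tetrasubstituted alkenyl triflate; the C6 stereocentre is erased on purpose and the carbinol centre is remote from the base.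

**Step 3**
Reactants: 4 (R)-4-[(tert-butyldimethylsilyl)oxy]-2,6,6-trimethylcyclohex-1-en-1-yl trifluoromethanesulfonate; 5 trimethylsilylacetylene
Product: 7 (R)-tert-butyl[(4-ethynyl-3,5,5-trimethylcyclohex-3-en-1-yl)oxy]dimethylsilane, via trimethylsilyl enyne 6 (not isolated)
Conditions: Pd(PPh3)2Cl2 (5 mol %), CuI (10 mol %), Et3N, DMF, 60 °C; then K2CO3, MeOH, rt
Reagents that add atoms: trimethylsilylacetylene (5), C#C[Si](C)(C)C
Why: Sonogashira coupling of an alkenyl triflate with a terminal alkyne makes the C5–C6 bond; carbonate-catalysed methanolysis of the C–Si bond then frees the terminal alkyne in the same flask while the hindered secondary silyl ether stays.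

**Step 4**
Reactants: 7 (R)-tert-butyl[(4-ethynyl-3,5,5-trimethylcyclohex-3-en-1-yl)oxy]dimethylsilane; 8 pinacolborane
Product: 9 (R,E)-tert-butyldimethyl({3,5,5-trimethyl-4-[2-(4,4,5,5-tetramethyl-1,3,2-dioxaborolan-2-yl)ethenyl]cyclohex-3-en-1-yl}oxy)silane
Conditions: HBpin (1.5 equiv), Cp2ZrHCl (10 mol %), Et3N (10 mol %), THF, 60 °C
Reagents that add atoms: pinacolborane (8), CC1(C)OBOC1(C)C
Why: Cp2ZrHCl-catalysed hydroboration of a terminal alkyne is a syn anti-Markovnikov addition, so boron should end on the terminal carbon with (E) geometry; the tetrasubstituted ring alkene is inert to the catalyst.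

**Step 5**
Reactants: 9 (R,E)-tert-butyldimethyl({3,5,5-trimethyl-4-[2-(4,4,5,5-tetramethyl-1,3,2-dioxaborolan-2-yl)ethenyl]cyclohex-3-en-1-yl}oxy)silane
Product: 10 (R,E)-3,5,5-trimethyl-4-[2-(4,4,5,5-tetramethyl-1,3,2-dioxaborolan-2-yl)ethenyl]cyclohex-3-en-1-ol
Conditions: camphorsulfonic acid (0.2 equiv), MeOH/CH2Cl2, 0 °C → rt
Reagents that add atoms: none
Why: Acid-catalysed methanolysis of the silyl ether; the pinacol boronate and the diene should tolerate catalytic sulfonic acid in methanol, and fluoride is avoided because of the boron.

**Step 6**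
Reactants: 10 (R,E)-3,5,5-trimethyl-4-[2-(4,4,5,5-tetramethyl-1,3,2-dioxaborolan-2-yl)ethenyl]cyclohex-3-en-1-ol; 11 but-2-ynoic acid
Product: 12 (R,E)-3,5,5-trimethyl-4-[2-(4,4,5,5-tetramethyl-1,3,2-dioxaborolan-2-yl)ethenyl]cyclohex-3-en-1-yl but-2-ynoate
Conditions: DCC, DMAP (5 mol %), CH2Cl2, −20 → 0 °C
Reagents that add atoms: but-2-ynoic acid (11), CC#CC(=O)O
Why: Steglich esterification with retention at the carbinol carbon; the low temperature and the small amount of DMAP limit base-induced isomerisation of the ynoate to the allenoate.

**Step 7**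
Reactants: 12 (R,E)-3,5,5-trimethyl-4-[2-(4,4,5,5-tetramethyl-1,3,2-dioxaborolan-2-yl)ethenyl]cyclohex-3-en-1-yl but-2-ynoate
Product: 13 7α-(4,4,5,5-tetramethyl-1,3,2-dioxaborolan-2-yl)-12,13,14,15,16-pentanorlabda-5,8-dien-11,2α-olide
Conditions: 1,2-dichlorobenzene (0.01 M, degassed), BHT (10 mol %), 170 °C
Reagents that add atoms: none
Why: On heating, the tethered but-2-ynoate should add across the ring A diene C10=C5–C6=C7 in a concerted, thermally allowed suprafacial [4+2] cycloaddition in which C9 bonds to C10 and C8 to C7. The closest known reaction type is the ester-tethered intramolecular Diels–Alder reaction of alkynoates with 1-vinylcyclohexene dienes, combined with the known use of 1-boryl-1,3-dienes as diene partners. Ring B is the cycloadduct ring itself (a cyclohexa-1,4-diene with C5=C6 and C8=C9), and the lactone closes as a six-membered ring through the four-atom tether C1–C2–O–C11, so that it bridges C2 and C10 of ring A. C10 is set by the tether: the ester on the 2α oxygen can reach only the α face of C10, so the C10–C9 bond forms cis to O2 and the methyl ends β. C7 is set by the (E) geometry of the alkenylboronate: boron is the outside substituent of the diene terminus and therefore ends cis to C1 and anti to the C10 methyl, that is 7α. The alkyne has no endo or exo issue, and the regiochemistry is fixed because only the tethered orientation can reach the diene. The step needs the diene in its twisted s-cis form, the ester in its less populated E rotamer and the C2 oxygen pseudo-axial, which is why high temperature, high dilution and a radical inhibitor are proposed; the pinacol ester is kept because allylic pinacol boronates should resist 1,3-boron shifts under these conditions.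

**Step 8**
Reactants: 13 7α-(4,4,5,5-tetramethyl-1,3,2-dioxaborolan-2-yl)-12,13,14,15,16-pentanorlabda-5,8-dien-11,2α-olide
Product: 14 7α-hydroxy-12,13,14,15,16-pentanorlabda-5,8-dien-11,2α-olide
Conditions: NaBO3·4H2O, THF/H2O (1:1), 0 °C → rt
Reagents that add atoms: sodium perborate, [Na+].[Na+].O[B-]1(O)OO[B-](O)(O)OO1
Why: Perborate oxidation of the allylic C–B bond proceeds by 1,2-migration of C7 from boron to oxygen with retention and without allylic transposition, giving the 7α-ol; the mild oxidant should spare the unsaturated lactone.

**Step 9**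
Reactants: 14 7α-hydroxy-12,13,14,15,16-pentanorlabda-5,8-dien-11,2α-olide
Product: 15 7α-[(tert-butyldimethylsilyl)oxy]-12,13,14,15,16-pentanorlabda-5,8-dien-11,2α-olide
Conditions: TBSOTf, 2,6-lutidine, CH2Cl2, −78 °C
Reagents that add atoms: tert-butyldimethylsilyl trifluoromethanesulfonate, CC(C)(C)[Si](C)(C)OS(=O)(=O)C(F)(F)F
Why: Silylation of a hindered secondary allylic alcohol with a silyl triflate and a hindered pyridine base; an ether is chosen because an acyloxy group on C7 would be eliminated from the β-boryl intermediate of step 12.

**Step 10**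
Reactants: 15 7α-[(tert-butyldimethylsilyl)oxy]-12,13,14,15,16-pentanorlabda-5,8-dien-11,2α-olide
Product: 16 7α-[(tert-butyldimethylsilyl)oxy]-12,13,14,15,16-pentanorlabda-5,8-diene-2α,11-diol
Conditions: i-Bu2AlH (4 equiv), CH2Cl2, −78 → 0 °C; aq. potassium sodium tartrate
Reagents that add atoms: none
Why: Twofold 1,2-hydride reduction of the unsaturated lactone cuts the tether and gives the primary allylic alcohol at C11 and the free 2α-hydroxyl; with the bridge gone, ring A can relax to the chair with the C10 methyl axial, which the next stereoselective steps rely on.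

**Step 11**
Reactants: 16 7α-[(tert-butyldimethylsilyl)oxy]-12,13,14,15,16-pentanorlabda-5,8-diene-2α,11-diol
Product: 17 7α-[(tert-butyldimethylsilyl)oxy]-12,13,14,15,16-pentanorlabda-5,8-diene-2α,11-diyl diacetate
Conditions: Ac2O, pyridine, DMAP (cat.), CH2Cl2, 0 °C → rt
Reagents that add atoms: acetic anhydride, CC(=O)OC(C)=O
Why: Routine acetylation of a primary and an unhindered secondary alcohol; the acetates shield both hydroxyls from the oxidant of step 13 and are removed by the hydride of step 14 without a separate step.

**Step 12**
Reactants: 17 7α-[(tert-butyldimethylsilyl)oxy]-12,13,14,15,16-pentanorlabda-5,8-diene-2α,11-diyl diacetate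
Product: 19 7α-[(tert-butyldimethylsilyl)oxy]-6α-hydroxy-12,13,14,15,16-pentanor-5α-labd-8-ene-2α,11-diyl diacetate, via 6α-alkylborane 18 (not isolated)
Conditions: BH3·THF (3 equiv), THF, 0 °C → rt; then NaBO3·4H2O, H2O, rt
Reagents that add atoms: sodium perborate, [Na+].[Na+].O[B-]1(O)OO[B-](O)(O)OO1; borane–tetrahydrofuran (boron of 18 only), [BH3-][O+]1CCCC1
Why: Hydroboration–oxidation: borane adds syn across the trisubstituted C5=C6 bond with boron on the less substituted C6 and from the α face, because the β face is screened by the axial C10 methyl and the 4β methyl; this sets the 5α-H trans fusion and a 6α C–B bond that is oxidised with retention. The tetrasubstituted C8=C9 bond is too hindered to react and the acetates should survive borane at this temperature and the perborate work-up.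

**Step 13**
Reactants: 19 7α-[(tert-butyldimethylsilyl)oxy]-6α-hydroxy-12,13,14,15,16-pentanor-5α-labd-8-ene-2α,11-diyl diacetate
Product: 20 7α-[(tert-butyldimethylsilyl)oxy]-6-oxo-12,13,14,15,16-pentanor-5α-labd-8-ene-2α,11-diyl diacetate
Conditions: Dess–Martin periodinane, CH2Cl2, 0 °C → rt
Reagents that add atoms: none
Why: Dess–Martin oxidation of the only free hydroxyl under base-free conditions, chosen so that the C7 hydrogen, which becomes α to the ketone and is allylic, is never exposed to base.

**Step 14**
Reactants: 20 7α-[(tert-butyldimethylsilyl)oxy]-6-oxo-12,13,14,15,16-pentanor-5α-labd-8-ene-2α,11-diyl diacetate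
Product: 21 7α-[(tert-butyldimethylsilyl)oxy]-12,13,14,15,16-pentanor-5α-labd-8-ene-2α,6β,11-triol
Conditions: LiAlH4, THF, −78 → 0 °C
Reagents that add atoms: none
Why: Hydride should attack the ketone from the open α face, since the β face carries two syn-axial methyl groups, giving the axial 6β-alcohol; the same reagent cleaves both acetates, so the C2 and C11 hydroxyls are freed in the same operation.

**Step 15**
Reactants: 21 7α-[(tert-butyldimethylsilyl)oxy]-12,13,14,15,16-pentanor-5α-labd-8-ene-2α,6β,11-triol
Product: 22 7α-[(tert-butyldimethylsilyl)oxy]-2α,6β-dihydroxy-12,13,14,15,16-pentanor-5α-labd-8-en-11-al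
Conditions: MnO2 (excess), CH2Cl2, rt
Reagents that add atoms: none
Why: MnO2 oxidises allylic alcohols selectively and only the C11 hydroxyl is allylic, the C7 oxygen being silylated; the 2α-hydroxyl cannot close onto the aldehyde because a 2,11-bridge is not accessible on the trans-fused skeleton.

**Step 16**
Reactants: 22 7α-[(tert-butyldimethylsilyl)oxy]-2α,6β-dihydroxy-12,13,14,15,16-pentanor-5α-labd-8-en-11-al
Product: 23 7α-[(tert-butyldimethylsilyl)oxy]-13,14,15,16-tetranor-5α-labda-8,11-diene-2α,6β-diol
Conditions: Ph3PCH3Br (5 equiv), KOt-Bu (4.8 equiv), THF, 0 °C → rt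
Reagents that add atoms: methyltriphenylphosphonium bromide, C[P+](c1ccccc1)(c1ccccc1)c1ccccc1.[Br-]
Why: Wittig methylenation of the enal; the two free hydroxyls are simply deprotonated by the excess ylide, and a slight excess of phosphonium salt over base keeps free alkoxide base low to limit deprotonation at C7.

**Step 17**
Reactants: 23 7α-[(tert-butyldimethylsilyl)oxy]-13,14,15,16-tetranor-5α-labda-8,11-diene-2α,6β-diol
Product: 24 13,14,15,16-tetranor-5α-labda-8,11-diene-2α,6β,7α-triol
Conditions: Bu4NF, THF, rt → 45 °C
Reagents that add atoms: none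
Why: Fluoride cleavage of the silyl ether; no base-sensitive group is present at this stage and no stereocentre is affected.

**Step 18**
Reactants: 24 13,14,15,16-tetranor-5α-labda-8,11-diene-2α,6β,7α-triol
Product: 25 13,14,15,16-tetranor-5α-labda-8,11-diene-2α,6β,7α-triyl triacetate
Conditions: Ac2O (excess), DMAP, Et3N, CH2Cl2, 40 °C
Reagents that add atoms: acetic anhydride, CC(=O)OC(C)=O
Why: DMAP-catalysed acetylation; the 2α- and 7α-hydroxyls should react readily and the axial 6β-hydroxyl is the reason for the excess reagent and gentle heating.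

**Step 19**
Reactants: 26 but-2-yn-1-ol
Product: 27 (but-2-yn-1-yloxy)(tert-butyl)dimethylsilane
Conditions: TBSCl, imidazole, CH2Cl2, rt
Reagents that add atoms: tert-butyldimethylsilyl chloride, CC(C)(C)[Si](C)(C)Cl
Why: Silyl ether formation; the bulky ether is there to steer zirconium away from the propargylic carbon in step 20, since a free propargylic alkoxide tends to direct the metal to the proximal carbon.

**Step 20**
Reactants: 27 (but-2-yn-1-yloxy)(tert-butyl)dimethylsilane
Product: 29 (E)-tert-butyl[(3-iodobut-2-en-1-yl)oxy]dimethylsilane, via alkenylzirconocene chloride 28 (not isolated)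
Conditions: Cp2ZrHCl (2 equiv), THF, rt → 45 °C; then I2, 0 °C
Reagents that add atoms: iodine, II; Cp2ZrHCl (zirconium of 28 only), [H][Zr](Cl)(C1C=CC=C1)C1C=CC=C1
Why: Hydrozirconation is a syn addition, and with excess Cp2ZrHCl the alkenylzirconium should equilibrate to the isomer with the metal on the methyl-bearing carbon, distal to the silyloxymethyl group; iodinolysis of the C–Zr bond occurs with retention and gives the (E)-iodide.

**Step 21**
Reactants: 29 (E)-tert-butyl[(3-iodobut-2-en-1-yl)oxy]dimethylsilane
Product: 30 (E)-3-iodobut-2-en-1-ol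
Conditions: camphorsulfonic acid (0.1 equiv), MeOH, 0 °C
Reagents that add atoms: none
Why: Acid-catalysed methanolysis of a primary allylic silyl ether; the alkenyl iodide and its geometry are unaffected.

**Step 22**
Reactants: 25 13,14,15,16-tetranor-5α-labda-8,11-diene-2α,6β,7α-triyl triacetate; 30 (E)-3-iodobut-2-en-1-ol
Product: 32 (13E)-15-hydroxy-5α-labda-8,13-diene-2α,6β,7α-triyl triacetate (CNP0305346.2), via alkyl-9-BBN adduct 31 (not isolated)
Conditions: 9-BBN (1.5 equiv), THF, 0 °C → rt; then 30, Pd(dppf)Cl2 (5 mol %), AsPh3 (5 mol %), Cs2CO3, DMF/H2O, rt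
Reagents that add atoms: (E)-3-iodobut-2-en-1-ol (30), C/C(I)=C\CO; 9-borabicyclo[3.3.1]nonane (boron of 31 only), B1C2CCCC1CCC2
Why: 9-BBN should hydroborate the monosubstituted vinyl group at its terminal carbon and leave the tetrasubstituted alkene and the esters alone; B-alkyl Suzuki–Miyaura coupling of the primary alkylborane with the alkenyl iodide then forms C12–C13 with retention of the (E) geometry and is expected to tolerate the free hydroxyl and the acetates at room temperature.

## Compound list

1 | (4R,6R)-4-hydroxy-2,2,6-trimethylcyclohexan-1-one (actinol) | O[C@H]1CC(C)(C)C(=O)[C@H](C)C1 | starting material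
2 | (4R,6R)-4-[(tert-butyldimethylsilyl)oxy]-2,2,6-trimethylcyclohexan-1-one | CC(C)(C)[Si](C)(C)O[C@H]1CC(C)(C)C(=O)[C@H](C)C1 | intermediate
3 | lithium (R)-4-[(tert-butyldimethylsilyl)oxy]-2,6,6-trimethylcyclohex-1-en-1-olate (formed in the flask) | CC(C)(C)[Si](C)(C)O[C@H]1CC(C)(C)C(O[Li])=C(C)C1 | intermediate
4 | (R)-4-[(tert-butyldimethylsilyl)oxy]-2,6,6-trimethylcyclohex-1-en-1-yl trifluoromethanesulfonate | CC(C)(C)[Si](C)(C)O[C@H]1CC(C)(C)C(OS(=O)(=O)C(F)(F)F)=C(C)C1 | intermediate
5 | trimethylsilylacetylene | C#C[Si](C)(C)C | starting material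
6 | (R)-tert-butyldimethyl({3,5,5-trimethyl-4-[(trimethylsilyl)ethynyl]cyclohex-3-en-1-yl}oxy)silane (formed in the flask) | CC(C)(C)[Si](C)(C)O[C@H]1CC(C)(C)C(C#C[Si](C)(C)C)=C(C)C1 | intermediate
7 | (R)-tert-butyl[(4-ethynyl-3,5,5-trimethylcyclohex-3-en-1-yl)oxy]dimethylsilane | CC(C)(C)[Si](C)(C)O[C@H]1CC(C)(C)C(C#C)=C(C)C1 | intermediate
8 | pinacolborane (4,4,5,5-tetramethyl-1,3,2-dioxaborolane) | CC1(C)OBOC1(C)C | starting material
9 | (R,E)-tert-butyldimethyl({3,5,5-trimethyl-4-[2-(4,4,5,5-tetramethyl-1,3,2-dioxaborolan-2-yl)ethenyl]cyclohex-3-en-1-yl}oxy)silane | CC(C)(C)[Si](C)(C)O[C@H]1CC(C)(C)C(/C=C/B2OC(C)(C)C(C)(C)O2)=C(C)C1 | intermediate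
10 | (R,E)-3,5,5-trimethyl-4-[2-(4,4,5,5-tetramethyl-1,3,2-dioxaborolan-2-yl)ethenyl]cyclohex-3-en-1-ol | O[C@H]1CC(C)(C)C(/C=C/B2OC(C)(C)C(C)(C)O2)=C(C)C1 | intermediate
11 | but-2-ynoic acid | CC#CC(=O)O | starting material
12 | (R,E)-3,5,5-trimethyl-4-[2-(4,4,5,5-tetramethyl-1,3,2-dioxaborolan-2-yl)ethenyl]cyclohex-3-en-1-yl but-2-ynoate | CC#CC(=O)O[C@H]1CC(C)(C)C(/C=C/B2OC(C)(C)C(C)(C)O2)=C(C)C1 | intermediate
13 | 7α-(4,4,5,5-tetramethyl-1,3,2-dioxaborolan-2-yl)-12,13,14,15,16-pentanorlabda-5,8-dien-11,2α-olide (10β-methyl) | O=C3O[C@H]1CC(C)(C)C2=C[C@@H](B4OC(C)(C)C(C)(C)O4)C(C)=C3[C@@]2(C)C1 | intermediate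
14 | 7α-hydroxy-12,13,14,15,16-pentanorlabda-5,8-dien-11,2α-olide | O=C3O[C@H]1CC(C)(C)C2=C[C@@H](O)C(C)=C3[C@@]2(C)C1 | intermediate
15 | 7α-[(tert-butyldimethylsilyl)oxy]-12,13,14,15,16-pentanorlabda-5,8-dien-11,2α-olide | O=C3O[C@H]1CC(C)(C)C2=C[C@@H](O[Si](C)(C)C(C)(C)C)C(C)=C3[C@@]2(C)C1 | intermediate
16 | 7α-[(tert-butyldimethylsilyl)oxy]-12,13,14,15,16-pentanorlabda-5,8-diene-2α,11-diol | O[C@H]1CC(C)(C)C2=C[C@@H](O[Si](C)(C)C(C)(C)C)C(C)=C(CO)[C@@]2(C)C1 | intermediate
17 | 7α-[(tert-butyldimethylsilyl)oxy]-12,13,14,15,16-pentanorlabda-5,8-diene-2α,11-diyl diacetate | CC(=O)O[C@H]1CC(C)(C)C2=C[C@@H](O[Si](C)(C)C(C)(C)C)C(C)=C(COC(C)=O)[C@@]2(C)C1 | intermediate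
18 | 6α-boranyl-7α-[(tert-butyldimethylsilyl)oxy]-12,13,14,15,16-pentanor-5α-labd-8-ene-2α,11-diyl diacetate (formed in the flask) | CC(=O)O[C@H]1CC(C)(C)[C@@H]2[C@@H](B)[C@@H](O[Si](C)(C)C(C)(C)C)C(C)=C(COC(C)=O)[C@@]2(C)C1 | intermediate
19 | 7α-[(tert-butyldimethylsilyl)oxy]-6α-hydroxy-12,13,14,15,16-pentanor-5α-labd-8-ene-2α,11-diyl diacetate | CC(=O)O[C@H]1CC(C)(C)[C@@H]2[C@@H](O)[C@@H](O[Si](C)(C)C(C)(C)C)C(C)=C(COC(C)=O)[C@@]2(C)C1 | intermediate
20 | 7α-[(tert-butyldimethylsilyl)oxy]-6-oxo-12,13,14,15,16-pentanor-5α-labd-8-ene-2α,11-diyl diacetate | CC(=O)O[C@H]1CC(C)(C)[C@@H]2C(=O)[C@@H](O[Si](C)(C)C(C)(C)C)C(C)=C(COC(C)=O)[C@@]2(C)C1 | intermediate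
21 | 7α-[(tert-butyldimethylsilyl)oxy]-12,13,14,15,16-pentanor-5α-labd-8-ene-2α,6β,11-triol | O[C@H]1CC(C)(C)[C@@H]2[C@H](O)[C@@H](O[Si](C)(C)C(C)(C)C)C(C)=C(CO)[C@@]2(C)C1 | intermediate
22 | 7α-[(tert-butyldimethylsilyl)oxy]-2α,6β-dihydroxy-12,13,14,15,16-pentanor-5α-labd-8-en-11-al | O[C@H]1CC(C)(C)[C@@H]2[C@H](O)[C@@H](O[Si](C)(C)C(C)(C)C)C(C)=C(C=O)[C@@]2(C)C1 | intermediate
23 | 7α-[(tert-butyldimethylsilyl)oxy]-13,14,15,16-tetranor-5α-labda-8,11-diene-2α,6β-diol | O[C@H]1CC(C)(C)[C@@H]2[C@H](O)[C@@H](O[Si](C)(C)C(C)(C)C)C(C)=C(C=C)[C@@]2(C)C1 | intermediate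
24 | 13,14,15,16-tetranor-5α-labda-8,11-diene-2α,6β,7α-triol | O[C@H]1CC(C)(C)[C@@H]2[C@H](O)[C@@H](O)C(C)=C(C=C)[C@@]2(C)C1 | intermediate
25 | 13,14,15,16-tetranor-5α-labda-8,11-diene-2α,6β,7α-triyl triacetate | CC(=O)O[C@H]1CC(C)(C)[C@@H]2[C@H](OC(C)=O)[C@@H](OC(C)=O)C(C)=C(C=C)[C@@]2(C)C1 | intermediate
26 | but-2-yn-1-ol | CC#CCO | starting material
27 | (but-2-yn-1-yloxy)(tert-butyl)dimethylsilane | CC#CCO[Si](C)(C)C(C)(C)C | intermediate
28 | chlorobis(cyclopentadienyl)[(E)-4-(tert-butyldimethylsilyloxy)but-2-en-2-yl]zirconium (formed in the flask) | C/C(=C\CO[Si](C)(C)C(C)(C)C)[Zr](Cl)(C1C=CC=C1)C1C=CC=C1 | intermediate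
29 | (E)-tert-butyl[(3-iodobut-2-en-1-yl)oxy]dimethylsilane | C/C(I)=C\CO[Si](C)(C)C(C)(C)C | intermediate
30 | (E)-3-iodobut-2-en-1-ol | C/C(I)=C\CO | intermediate
31 | 12-(9-borabicyclo[3.3.1]nonan-9-yl)-13,14,15,16-tetranor-5α-labd-8-ene-2α,6β,7α-triyl triacetate (formed in the flask) | CC(=O)O[C@H]1CC(C)(C)[C@@H]2[C@H](OC(C)=O)[C@@H](OC(C)=O)C(C)=C(CCB3C4CCCC3CCC4)[C@@]2(C)C1 | intermediate
32 | (13E)-15-hydroxy-5α-labda-8,13-diene-2α,6β,7α-triyl triacetate (CNP0305346.2) | CC(=O)O[C@H]1CC(C)(C)[C@@H]2[C@H](OC(C)=O)[C@@H](OC(C)=O)C(C)=C(CC/C(C)=C/CO)[C@@]2(C)C1 | target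

## Step count and least certain steps

Total: 22 steps. Longest linear sequence: 19 steps (steps 1–18, then step 22); steps 19–21 make the coupling partner 30.

**Step 7 (key step).** The cycloaddition may fail to occur below the temperature at which the diene isomerises by 1,5-hydrogen shift or the ester decomposes. The reacting conformation needs the E rotamer of the ester and a pseudo-axial C2 oxygen that is syn to the 4α methyl. The diene terminus is tetrasubstituted, and the bridged product holds the 4α methyl close to the lactone.
Fallback: a more reactive, bent dienophile on the same tether. Alcohol 10 would be esterified with but-3-ynoic acid (DCC) to the but-3-ynoate F1. Catalytic Et3N should isomerise F1 to the buta-2,3-dienoate F2. Allenoates are markedly better dienophiles than alkynoates, and heating F2 at a lower temperature should give the 8(17)-methylene lactone F3 by addition of the α,β bond of the allene across the same diene, with the same control of C10 and C7. Treatment of F3 with DBU should move the exocyclic alkene into conjugation and give 13, where the route is rejoined.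

**Step 12.** Borane may attack slowly, or from the β face. The carbon that receives boron lies next to the 7α silyloxy group, allylic oxygen tends to direct boranes to the opposite face, and a slow reaction would expose the acetates to borane.
Fallback: a hydroxyl-directed epoxidation followed by radical opening, setting out from 14. VO(acac)2 and t-BuOOH should epoxidise C5=C6 syn to the free 7α-hydroxyl, the C8=C9 bond being deactivated by the lactone carbonyl, to give the 5α,6α-epoxy alcohol F4. Silylation as in step 9 would give F5, reduction as in step 10 the epoxy diol F6, and acetylation as in step 11 the epoxy diacetate F7. Cp2TiCl (from Cp2TiCl2 and Mn) with 1,4-cyclohexadiene should open the epoxide homolytically at the tertiary C5. Hydrogen-atom transfer to the C5 radical from the less hindered α face then gives 19, where the route is rejoined.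

**Step 16.** The basic ylide may remove the C7 hydrogen of the hindered enal (γ to the carbonyl) faster than it adds to the aldehyde, with loss of C7 configuration or migration of the double bond.
Fallback: a two-stage Peterson olefination from 22. The weakly basic organocerium reagent from (CH3)3SiCH2MgCl and CeCl3 should add to the aldehyde to give the β-hydroxysilane F8. KH in THF should then cause syn elimination to 23, at a stage where no acidic C7 hydrogen remains next to a carbonyl.

**Step 22.** Zerovalent palladium may insert into the allylic C7 acetate, the aqueous carbonate may cleave or shift acetates, and 9-BBN may add only slowly to the twisted diene.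
Fallback: couple before any acetate exists, setting out from 23. Alcohol 30 would be converted with 4-methoxybenzyl trichloroacetimidate and catalytic acid into the 4-methoxybenzyl ether F9. Hydroboration of 23 with excess 9-BBN and coupling with F9 under the same palladium conditions should give the silyl ether diol F10. Bu4NF would give the triol F11, acetylation as in step 18 the triacetate F12, and DDQ in wet CH2Cl2 should remove the 4-methoxybenzyl group to give 32.

## Further compounds

F1 | step 7 | (R,E)-3,5,5-trimethyl-4-[2-(4,4,5,5-tetramethyl-1,3,2-dioxaborolan-2-yl)ethenyl]cyclohex-3-en-1-yl but-3-ynoate | C#CCC(=O)O[C@H]1CC(C)(C)C(/C=C/B2OC(C)(C)C(C)(C)O2)=C(C)C1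
F2 | step 7 | (R,E)-3,5,5-trimethyl-4-[2-(4,4,5,5-tetramethyl-1,3,2-dioxaborolan-2-yl)ethenyl]cyclohex-3-en-1-yl buta-2,3-dienoate | C=C=CC(=O)O[C@H]1CC(C)(C)C(/C=C/B2OC(C)(C)C(C)(C)O2)=C(C)C1
F3 | step 7 | 7α-(4,4,5,5-tetramethyl-1,3,2-dioxaborolan-2-yl)-12,13,14,15,16-pentanorlabda-5,8(17)-dien-11,2α-olide (C9 configuration left open, removed on isomerisation) | O=C3O[C@H]1CC(C)(C)C2=C[C@@H](B4OC(C)(C)C(C)(C)O4)C(=C)C3[C@@]2(C)C1
F4 | step 12 | 5α,6α-epoxy-7α-hydroxy-12,13,14,15,16-pentanorlabd-8-en-11,2α-olide | O=C4O[C@H]1CC(C)(C)[C@@]25O[C@H]5[C@@H](O)C(C)=C4[C@@]2(C)C1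
F5 | step 12 | 7α-[(tert-butyldimethylsilyl)oxy]-5α,6α-epoxy-12,13,14,15,16-pentanorlabd-8-en-11,2α-olide | O=C4O[C@H]1CC(C)(C)[C@@]25O[C@H]5[C@@H](O[Si](C)(C)C(C)(C)C)C(C)=C4[C@@]2(C)C1
F6 | step 12 | 7α-[(tert-butyldimethylsilyl)oxy]-5α,6α-epoxy-12,13,14,15,16-pentanorlabd-8-ene-2α,11-diol | O[C@H]1CC(C)(C)[C@@]25O[C@H]5[C@@H](O[Si](C)(C)C(C)(C)C)C(C)=C(CO)[C@@]2(C)C1
F7 | step 12 | 7α-[(tert-butyldimethylsilyl)oxy]-5α,6α-epoxy-12,13,14,15,16-pentanorlabd-8-ene-2α,11-diyl diacetate | CC(=O)O[C@H]1CC(C)(C)[C@@]25O[C@H]5[C@@H](O[Si](C)(C)C(C)(C)C)C(C)=C(COC(C)=O)[C@@]2(C)C1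
F8 | step 16 | 7α-[(tert-butyldimethylsilyl)oxy]-12-(trimethylsilyl)-13,14,15,16-tetranor-5α-labd-8-ene-2α,6β,11-triol (C11 configuration left open, removed on elimination) | O[C@H]1CC(C)(C)[C@@H]2[C@H](O)[C@@H](O[Si](C)(C)C(C)(C)C)C(C)=C(C(O)C[Si](C)(C)C)[C@@]2(C)C1
F9 | step 22 | 1-({[(E)-3-iodobut-2-en-1-yl]oxy}methyl)-4-methoxybenzene | COc1ccc(COC/C=C(\C)I)cc1
F10 | step 22 | (13E)-7α-[(tert-butyldimethylsilyl)oxy]-15-[(4-methoxybenzyl)oxy]-5α-labda-8,13-diene-2α,6β-diol | O[C@H]1CC(C)(C)[C@@H]2[C@H](O)[C@@H](O[Si](C)(C)C(C)(C)C)C(C)=C(CC/C(C)=C/COCc3ccc(OC)cc3)[C@@]2(C)C1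
F11 | step 22 | (13E)-15-[(4-methoxybenzyl)oxy]-5α-labda-8,13-diene-2α,6β,7α-triol | O[C@H]1CC(C)(C)[C@@H]2[C@H](O)[C@@H](O)C(C)=C(CC/C(C)=C/COCc3ccc(OC)cc3)[C@@]2(C)C1
F12 | step 22 | (13E)-15-[(4-methoxybenzyl)oxy]-5α-labda-8,13-diene-2α,6β,7α-triyl triacetate | CC(=O)O[C@H]1CC(C)(C)[C@@H]2[C@H](OC(C)=O)[C@@H](OC(C)=O)C(C)=C(CC/C(C)=C/COCc3ccc(OC)cc3)[C@@]2(C)C1
A1 | alternative 1 | trans-fused 2-(triisopropylsilyloxy) 6,9-enedione (Diels–Alder product after C5 epimerisation) | CC(C)[Si](C(C)C)(C(C)C)OC1=CC(C)(C)[C@@H]2C(=O)C=C(C)C(=O)[C@@]2(C)C1
A2 | alternative 1 | 2,6-dimethyl-1,4-benzoquinone | CC1=CC(=O)C=C(C)C1=O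
A3 | alternative 1 | triisopropyl[(4-methylpenta-1,3-dien-2-yl)oxy]silane | C=C(O[Si](C(C)C)(C(C)C)C(C)C)C=C(C)C
A4 | alternative 2 | methylenecyclobutane photoadduct fused at C1–C10 | O=C1CC(C)(C)[C@H](COCc2ccccc2)[C@@]3(C)CC(=C)[C@@H]13
A5 | alternative 2 | 4-[(benzyloxy)methyl]-3,5,5-trimethylcyclohex-2-en-1-one (single enantiomer at C4 of the ring) | O=C1CC(C)(C)[C@H](COCc2ccccc2)C(C)=C1
A6 | alternative 2 | propa-1,2-diene (allene) | C=C=C
A7 | alternative 3 | trans-fused 6α-nitro-7α-(4-methoxybenzyloxy) decalin with C8=C9 and a ketal-protected chain | CC(C)(C)[Si](C)(C)O[C@H]1CC(C)(C)[C@@H]2[C@@H]([N+](=O)[O-])[C@@H](OCc3ccc(OC)cc3)C(C)=C(CCC3(C)OCCO3)[C@@]2(C)C1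
A8 | alternative 3 | acyclic (E)-nitroalkene triene precursor with C2 silyl ether | [O-][N+](=O)/C=C/C(C)(C)C[C@H](O[Si](C)(C)C(C)(C)C)C/C(C)=C(CCC1(C)OCCO1)/C(C)=C/OCc1ccc(OC)cc1
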